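**Plan**

- Retrosynthesis: the N1–CH3 bond is cut first. The quinolone C2–C3 bond is cut next (Camps), and the two carbonyl carbons so exposed are rejoined as the C2=C3 bond of an indole.
- Enabling feature: C4 (carbonyl carbon), C3 (ring CH) and C2 (bearing the C14 chain) of the nitrogen ring correspond atom for atom to C3, the 3-methyl carbon and C2 of 3-methyl-2-tetradecylindole. The six-membered ring is therefore the indole five-membered ring with the methyl carbon inserted.
- Last cut: the C1'–C2' bond of the side chain, which leads to 2,3-dimethylindole and 1-bromotridecane.
- Forward: the chain is joined first (step 1). The five-membered ring is then opened at C2=C3 and the six-membered nitrogen ring closed in the same flask (step 2). Nitrogen is methylated last (step 3); the benzene ring is carried through unchanged.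
- Stereochemistry: the target has no stereocentre and no stereogenic double bond, so nothing has to be controlled.

Key step: step 2

Assumption: the target is achiral; the transient intermediates 7 and 8 are racemic and drawn without stereodescriptors, and the anionic species of step 2 are listed in their neutral forms.

**Route**

Step 1
Reactants: 1 2,3-dimethyl-1H-indole; 2 1-bromotridecane
Product: 6 3-methyl-2-tetradecyl-1H-indole, via lithium 2,3-dimethylindole-1-carboxylate 3 (not isolated), via lithium 2-(lithiomethyl)-3-methylindole-1-carboxylate 4 (not isolated), via lithium 3-methyl-2-tetradecylindole-1-carboxylate 5 (not isolated)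
Conditions: n-BuLi, THF, −70 °C; CO2 (g), then excess CO2 removed in vacuo, fresh THF; t-BuLi, −70 to −20 °C; 2, −70 °C to rt; 1 M HCl, rt
Reagents that add atoms: none
Why: Transient N-carboxylation with directed lateral lithiation, precedented on 2-methylindole and on 2,3-dialkylindoles such as tetrahydrocarbazole: the lithium carbamate masks N–H and steers t-BuLi to the adjacent 2-methyl group rather than the remote 3-methyl group, the stabilised 2-indolylmethyllithium undergoes SN2 alkylation by the primary bromide, and acid work-up decarboxylates the carbamic acid.

Step 2
Reactants: 6 3-methyl-2-tetradecyl-1H-indole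
Product: 10 2-tetradecylquinolin-4(1H)-one, via 3-hydroperoxy-3-methyl-2-tetradecyl-3H-indole 7 (not isolated), via 7b-methyl-2a-tetradecyl-2a,7b-dihydro-3H-[1,2]dioxeto[3,4-b]indole 8 (not isolated), via N-(2-acetylphenyl)pentadecanamide 9 (not isolated)
Conditions: t-BuOK (4 equiv), O2 (1 atm), DMF, 0 °C to rt; then Ar, 60 °C; aq HCl to pH 7
Reagents that add atoms: dioxygen, O=O
Why: t-BuOK converts 6 into its indolyl anion, which is oxygenated by O2 at C3 (electron transfer, then radical recombination) to the peroxide anion of 7; this adds to the C2=N bond to give dioxetane 8, whose cycloreversion breaks the former indole C2–C3 bond and leaves keto amide 9 (Witkop cleavage). In the same basic medium the enolate of the acetyl group of 9 adds to the amide carbonyl and the adduct loses water (Camps cyclisation), which makes the quinolone C2–C3 bond, so that the old indole C3 ends as the C4 carbonyl, the old 3-methyl carbon as C3–H and the old C2 as C2 with its tetradecyl chain. The closest known reaction is the Winterfeldt oxidation of ring-fused 2,3-dialkylindoles to 4-quinolones with t-BuOK and O2 in DMF, and each half is also established on open-chain substrates (oxidative cleavage of 2,3-dimethylindole to the acetamido ketone; Camps closure of N-(2-acetylphenyl)alkanamides to 2-alkyl-4-quinolones). The one ring formed, the six-membered nitrogen ring, closes in a 6-(enolexo)-exo-trig manner, and no stereocentre is created, those of 7 and 8 being lost on cleavage. The selectivity needed is the direction of the Camps closure: in excess strong base the secondary amide of 9 is present as its nitrogen anion, which shuts down deprotonation of the amide α-CH2, so only the more acidic aryl methyl ketone enolises and the 4-quinolone rather than the isomeric 2-quinolone should form. Oxygen is replaced by argon once 6 is consumed so that this enolate is not oxygenated before it cyclises.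

Step 3
Reactants: 10 2-tetradecylquinolin-4(1H)-one
Product: 12 1-methyl-2-tetradecylquinolin-4(1H)-one, via sodium 2-tetradecylquinolin-4-olate 11 (not isolated)
Conditions: NaH, DMF, 0 °C; MeI, 0 °C to rt
Reagents that add atoms: iodomethane, CI
Why: Deprotonation gives the ambident quinolonate, and SN2 methylation by the soft electrophile MeI in a dipolar aprotic solvent should occur at nitrogen to give the vinylogous amide, which is also the thermodynamically preferred isomer (standard N-alkylation of 4-quinolones).

**Compound list**

1 | 2,3-dimethyl-1H-indole | Cc1[nH]c2ccccc2c1C | starting material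
2 | 1-bromotridecane | CCCCCCCCCCCCCBr | starting material
3 | lithium 2,3-dimethylindole-1-carboxylate | [Li+].[O-]C(=O)n1c(C)c(C)c2ccccc21 | intermediate
4 | lithium 2-(lithiomethyl)-3-methylindole-1-carboxylate | [Li+].[O-]C(=O)n1c(C[Li])c(C)c2ccccc21 | intermediate
5 | lithium 3-methyl-2-tetradecylindole-1-carboxylate | [Li+].[O-]C(=O)n1c(CCCCCCCCCCCCCC)c(C)c2ccccc21 | intermediate
6 | 3-methyl-2-tetradecyl-1H-indole | CCCCCCCCCCCCCCc1[nH]c2ccccc2c1C | intermediate
7 | 3-hydroperoxy-3-methyl-2-tetradecyl-3H-indole (racemic) | CCCCCCCCCCCCCCC1=Nc2ccccc2C1(C)OO | intermediate
8 | 7b-methyl-2a-tetradecyl-2a,7b-dihydro-3H-[1,2]dioxeto[3,4-b]indole (racemic, cis-fused) | CCCCCCCCCCCCCCC12Nc3ccccc3C1(C)OO2 | intermediate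
9 | N-(2-acetylphenyl)pentadecanamide | CCCCCCCCCCCCCCC(=O)Nc1ccccc1C(C)=O | intermediate
10 | 2-tetradecylquinolin-4(1H)-one | CCCCCCCCCCCCCCc1cc(=O)c2ccccc2[nH]1 | intermediate
11 | sodium 2-tetradecylquinolin-4-olate | [Na+].[O-]c1cc(CCCCCCCCCCCCCC)nc2ccccc12 | intermediate
12 | 1-methyl-2-tetradecylquinolin-4(1H)-one | CCCCCCCCCCCCCCc1cc(=O)c2ccccc2n1C | target

Total step count: 3
Longest linear sequence: 3 steps

**Steps most likely to fail, most doubtful first**

First, step 2. The methyl ketone enolate may be oxygenated further by O2 before it cyclises. The Camps closure may also stall on the deactivated amide anion at the temperature DMF tolerates. The fallback uncouples cleavage and ring closure and replaces the radical autoxidation by a two-electron oxidant. It sets out from 6: NaIO4 in THF/MeOH/H2O at rt should cleave the indole C2=C3 bond under neutral conditions to keto amide 9, which is now isolated. Heating 9 with NaOH in 1,4-dioxane at 110 °C (Camps cyclisation under conditions known to favour the 4-quinolone) should then give 10, where the route is rejoined. No compound outside the list is made (F0).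

Second, step 3. Alkylation of the ambident anion may be diverted to oxygen, because the nitrogen is flanked by the 2-alkyl chain and the peri C8–H. The fallback removes the ambiguity by turning oxygen into a leaving group and alkylating a nitrogen that is then the only nucleophilic site. It sets out from 10: POCl3 at 90 °C should give 4-chloro-2-tetradecylquinoline F1. MeOTf in CH2Cl2 at rt should quaternise the ring nitrogen to 4-chloro-1-methyl-2-tetradecylquinolin-1-ium trifluoromethanesulfonate F2. Aqueous NaOH in THF at rt should displace the activated 4-chloride (addition–elimination) and give the target 12 directly.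

Third, step 1. Lateral deprotonation may be incomplete, the long-chain bromide may undergo elimination instead of substitution, or nitrogen may be alkylated if carboxylation is incomplete. The fallback builds the same chain by olefination and hydrogenation instead of organolithium alkylation. It sets out from 2: heating with PPh3 in MeCN should give tridecyl(triphenyl)phosphonium bromide F3. NaN(SiMe3)2 in THF at 0 °C should convert it into tridecylidene(triphenyl)phosphorane F4. Two equivalents of F4 (the first is consumed by the N–H) react in a Wittig reaction with purchased 3-methyl-1H-indole-2-carbaldehyde (SMILES Cc1c(C=O)[nH]c2ccccc12) to give 3-methyl-2-[(Z)-tetradec-1-en-1-yl]-1H-indole F5; the alkene geometry is irrelevant. Hydrogenation with H2 over Pd/C in EtOAc should give 6, where the route is rejoined.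

**Further compounds**

F0 | step 2 | none | none
F1 | step 3 | 4-chloro-2-tetradecylquinoline | CCCCCCCCCCCCCCc1cc(Cl)c2ccccc2n1
F2 | step 3 | 4-chloro-1-methyl-2-tetradecylquinolin-1-ium trifluoromethanesulfonate | CCCCCCCCCCCCCCc1cc(Cl)c2ccccc2[n+]1C.[O-]S(=O)(=O)C(F)(F)F
F3 | step 1 | tridecyl(triphenyl)phosphonium bromide | CCCCCCCCCCCCC[P+](c1ccccc1)(c1ccccc1)c1ccccc1.[Br-]
F4 | step 1 | tridecylidene(triphenyl)phosphorane | CCCCCCCCCCCCC=P(c1ccccc1)(c1ccccc1)c1ccccc1
F5 | step 1 | 3-methyl-2-[(Z)-tetradec-1-en-1-yl]-1H-indole | CCCCCCCCCCCC/C=C\c1[nH]c2ccccc2c1C
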